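The readings are calculated with made-up constants, noise included.

Ask which of amber and grey ends with the longer chains, and reckon with the fraction of G left, not the fraction made.

| flask | G | Q | J | remark | time |
|---|---|---|---|---|---|
| alpha | 49 mM (fed, over 80 s) | 0.73 mM | 0.49 mM | run made earlier |  |
| amber | 49 mM (fed, over 80 s) | 0.490 mM | 0.49 mM |  | 2.5 h |
| grey | 49 mM (fed, over 80 s) | 0.490 mM | 1.0 mM |  | 2.5 h |

alpha run (percent of the G charged)

| time / min | E / % | G / % |
|---|---|---|
| 5.00 | 4.6 | 94.9 |
| 12.0 | 15.9 | 83.7 |
| 25.0 | 29.7 | 70.6 |
| 40.0 | 39.4 | 60.8 |
| 50.0 | 42.7 | 56.8 |

(each reading ± 0.3 percentage points)

* which of the two ends with the longer chains by the average number of monomer units in a chain (chains begun, living or dead) ("neither" if they lie within 10%) (amber / grey / neither)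
* average number of monomer units in a chain (chains begun, living or dead) at the end, amber
* average number of monomer units in a chain (chains begun, living or dead) at the end, grey

- the average divides the monomer in chains by the number of chains begun, living and dead together
- the numbers in the tables scatter by 0.3 percentage points (one standard deviation)
- the earlier runs do not show the number of chains; that part of a forecast is a guess
- no earlier run changes the charge of Q; that part of a forecast is a guess
- no earlier run changes the charge of J; that part of a forecast is a guess

Draw alpha as the logarithm of G left: its slope reads 0.0179 min⁻¹ between the first two readings and 0.00681 min⁻¹ between the last two, so the readings give a bend of 0.0266 min⁻¹. Continuing that bend past the last reading adds 0.224 to the logarithm, which puts alpha's level near 45.4% of G left.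

Now make my own guess, untested by any earlier run: each J starts one growing centre and each Q kills one. Alpha then stops with 32.9% of its Q left. On that guess the same centres consume G and Q, so take the logarithm of the fraction of G left over the logarithm of the fraction of Q left as a constant, the survival exponent, here 0.710.

Alpha's bend, set against its Q near mid-run, 0.447 mM, gives amber a clock of 34.4 min. With J and Q equal in amber, Q left falls as one over one plus time per clock. So I reckon that amber's E crosses G at 56.8 min, and that at the end Q left is 18.6% and G left 30.3%, a length of 69.7.

In grey, on the same guess, Q is the limiting reagent of the killing, so the centres fall towards 0.510 mM, and the same clock, run with that excess, brings my reckoned Q left at the end to 0.545%. Raised to the exponent, that leaves 2.47% of G, a length of 47.8, shorter than amber's.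

The forecast, taking “Q to act as a catalyst or activator”, names amber, with 48 for amber and 29 for grey: the same direction as mine, with shorter chains in both flasks.

The flask gives amber, with 75.0 for amber and 48.9 for grey.

    G + J → X (k = 0.0910 L mol⁻¹ min⁻¹)
    G + D → E + D, rate k2*[D]*[G] (k = 50.0 L mol⁻¹ min⁻¹)
    G + J → D + E (k = 6.50 L mol⁻¹ min⁻¹)
    D + Q → Z (k = 62.0 L mol⁻¹ min⁻¹)

Raise amber's Q left at the end, 19.1%, to the exponent 0.710, and G left comes to 30.9% against the 26.0% that stood there. Amber's flask read at 10 h, with Q left at 5.95%, gives 13.5% against 10.2%. The main reason for the gap between the flasks is their difference in J: grey stands at 48.9, and without that difference it stands at 75.0.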